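**Retrosynthetic overview**
- The target comes from its hexa-MOM ether by acetal hydrolysis; no skeletal bond is made after the coupling.
- The vinyl C(sp2)–O ether bond is cut into two C17 naphthalene halves: an (S)-configured O-silyl hydroxytrione, which already carries the only stereocentre, and a 2-fluoro-3-ethylnaphthoquinone. They are joined last by fluoride-catalysed addition–elimination.
- Both halves derive from one 2-hydroxy-3-ethylnaphthoquinone: asymmetric enolate hydroxylation then silylation gives the nucleophile, OH → Cl → F gives the electrophile.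
- The hydroxyquinone comes from an aryl bromide and 3-ethyl-4-methoxycyclobutenedione (aryllithium addition, thermal 4π-opening/6π-closure). The quinone ring is the only ring built, and it is formed onto the existing benzene ring.
- The aryl bromide comes from hydroquinone (MOM ether, ortho-bromination, IBX ortho-oxygenation); the cyclobutenedione comes from squaric acid and EtMgBr.

Assumption: the stereocentre in the SMILES is (S) (CIP order O > C(=O)–C(=O) > C(=O)–aryl > ethyl); racemic intermediates are written without stereo labels.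

**Step 1**
Reactants: 1 hydroquinone (benzene-1,4-diol)
Product: 2 4-(methoxymethoxy)phenol
Conditions: MOMCl (1.0 equiv), i-Pr2NEt, THF, 0 °C to rt
Reagents that add atoms: chloromethyl methyl ether (MOMCl), COCCl
Why: O-alkylation of one phenol by the α-chloro ether (MOM acetal formation) run to statistical mono-protection, with the bis-ether and recovered 1 separated and recycled.

**Step 2**
Reactants: 2 4-(methoxymethoxy)phenol
Product: 3 2-bromo-4-(methoxymethoxy)phenol
Conditions: NBS (1.0 equiv), MeCN, 0 °C
Reagents that add atoms: N-bromosuccinimide, O=C1CCC(=O)N1Br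
Why: electrophilic aromatic bromination in which the free hydroxyl, the strongest activator with its para position blocked, directs bromine to its own ortho carbon.

**Step 3**
Reactants: 3 2-bromo-4-(methoxymethoxy)phenol
Product: 5 3-bromo-5-(methoxymethoxy)benzene-1,2-diol, via o-quinone 4 (not isolated)
Conditions: IBX (1.1 equiv), DMF, rt; then aq Na2S2O4
Reagents that add atoms: 2-iodoxybenzoic acid (IBX), O=C1OI(=O)(O)c2ccccc12
Why: IBX ortho-oxygenation of a phenol, in which the aryloxy-iodane delivers oxygen intramolecularly to the only free ortho carbon and collapses to the o-quinone, which dithionite reduces to the catechol under neutral conditions that spare the MOM acetal.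

**Step 4**
Reactants: 5 3-bromo-5-(methoxymethoxy)benzene-1,2-diol
Product: 6 1-bromo-2,3,5-tris(methoxymethoxy)benzene
Conditions: MOMCl (2.5 equiv), i-Pr2NEt, CH2Cl2, 0 °C to rt
Reagents that add atoms: chloromethyl methyl ether (MOMCl), COCCl
Why: double MOM acetal formation gives a base-stable, acid-labile tris-ether whose ortho-alkoxy group later stabilises the aryllithium.

**Step 5**
Reactants: 7 squaric acid (3,4-dihydroxycyclobut-3-ene-1,2-dione)
Product: 8 dimethyl squarate (3,4-dimethoxycyclobut-3-ene-1,2-dione)
Conditions: HC(OMe)3, MeOH, reflux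
Reagents that add atoms: methanol, CO; trimethyl orthoformate, COC(OC)OC
Why: esterification of the vinylogous diacid, driven to completion because the orthoformate consumes the water formed.

**Step 6**
Reactants: 8 dimethyl squarate; 9 ethylmagnesium bromide
Product: 10 4-ethyl-4-hydroxy-2,3-dimethoxycyclobut-2-en-1-one (racemic)
Conditions: THF, −78 °C; aq NH4Cl
Reagents that add atoms: none
Why: Grignard 1,2-addition to one of the two equivalent vinylogous-ester carbonyls at low temperature, the racemic carbinol centre being destroyed in the next step.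

**Step 7**
Reactants: 10 4-ethyl-4-hydroxy-2,3-dimethoxycyclobut-2-en-1-one
Product: 11 3-ethyl-4-methoxycyclobut-3-ene-1,2-dione
Conditions: 12 M HCl (cat.), CH2Cl2, rt
Reagents that add atoms: none
Why: acid-mediated 1,3-transposition of a squarate adduct, in which the tertiary allylic alcohol ionises to a methoxy-stabilised cyclobutenyl cation that is hydrated at the methoxy-bearing terminus and loses methanol to give the cyclobutenedione.

**Step 8**
Reactants: 6 1-bromo-2,3,5-tris(methoxymethoxy)benzene; 11 3-ethyl-4-methoxycyclobut-3-ene-1,2-dione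
Product: 16 2-ethyl-3-hydroxy-5,6,8-tris(methoxymethoxy)naphthalene-1,4-dione, via aryllithium 12 (not isolated), via hydroxycyclobutenone 13 (not isolated), via naphthohydroquinone 14 (not isolated), via methoxyquinone 15 (not isolated)
Conditions: n-BuLi, THF, −78 °C, then 11, −78 °C, aq NH4Cl; crude in p-xylene, 138 °C; Ag2O, rt; 1 M NaOH, THF–MeOH, rt, then 1 M HCl
Reagents that add atoms: sodium hydroxide, [Na+].[OH-]
Why: Br–Li exchange and 1,2-addition to the ketone-like carbonyl next to C–OMe (the other carbonyl is a deactivated vinylogous ester) give the acid-sensitive carbinol, which on heating undergoes the Moore ring expansion (4π-electrocyclic opening with hydroxyl rotating outward to an aryl vinylketene, 6π-closure on the only free ortho carbon, tautomerisation) with the regiochemistry fixed by the addition site, after which Ag2O oxidises the hydroquinone, hydroxide saponifies the vinylogous methyl ester by addition–elimination, and the acidic product is purified by acid–base extraction.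

**Step 9**
Reactants: 16 2-ethyl-3-hydroxy-5,6,8-tris(methoxymethoxy)naphthalene-1,4-dione
Product: 17 (3S)-3-ethyl-3-hydroxy-5,7,8-tris(methoxymethoxy)naphthalene-1,2,4(3H)-trione
Conditions: NaN(SiMe3)2 (1.05 equiv), THF, −78 °C; (+)-[(8,8-dichlorocamphoryl)sulfonyl]oxaziridine (1.3 equiv), −78 to −20 °C; AcOH quench at −78 °C; recrystallise
Reagents that add atoms: (+)-[(8,8-dichlorocamphoryl)sulfonyl]oxaziridine, CC1(C)C2CCC13CS(=O)(=O)N4OC34C2(Cl)Cl
Why: Davis asymmetric enolate hydroxylation, in which the planar sodium enolate is oxidised at the ethyl-bearing carbon by the chiral N-sulfonyloxaziridine whose camphor framework shields one face (reagent control, assigned to the (S)-product by analogy with 2-ethyl-1-tetralone enolates, to be confirmed by X-ray, with the antipodal reagent used instead if the sense is opposite), and the product has no α-hydrogen so the new quaternary centre cannot epimerise.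

**Step 10**
Reactants: 17 (3S)-3-ethyl-3-hydroxy-5,7,8-tris(methoxymethoxy)naphthalene-1,2,4(3H)-trione
Product: 18 (3S)-3-ethyl-5,7,8-tris(methoxymethoxy)-3-(trimethylsilyloxy)naphthalene-1,2,4(3H)-trione
Conditions: 1-(trimethylsilyl)imidazole (1.5 equiv), CH2Cl2, rt
Reagents that add atoms: 1-(trimethylsilyl)imidazole, C[Si](C)(C)n1ccnc1
Why: neutral O-silylation of the tertiary alcohol (no enolisable position, no acid to touch the MOM groups) masks the base-labile α-ketol and sets up fluoride-triggered release of the alkoxide, with the stereocentre untouched.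

**Step 11**
Reactants: 16 2-ethyl-3-hydroxy-5,6,8-tris(methoxymethoxy)naphthalene-1,4-dione
Product: 19 3-chloro-2-ethyl-5,6,8-tris(methoxymethoxy)naphthalene-1,4-dione
Conditions: 1-chloro-N,N,2-trimethylprop-1-en-1-amine (1.2 equiv), CH2Cl2, 0 °C to rt
Reagents that add atoms: 1-chloro-N,N,2-trimethylprop-1-en-1-amine (Ghosez reagent), CC(C)=C(Cl)N(C)C
Why: the Ghosez α-chloroenamine converts the vinylogous carboxylic acid into the vinylogous acid chloride (O-activation, then chloride addition–elimination) without releasing HCl, so the MOM acetals survive.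

**Step 12**
Reactants: 19 3-chloro-2-ethyl-5,6,8-tris(methoxymethoxy)naphthalene-1,4-dione
Product: 20 2-ethyl-3-fluoro-5,6,8-tris(methoxymethoxy)naphthalene-1,4-dione
Conditions: AgF (1.5 equiv), MeCN, rt, dark
Reagents that add atoms: silver fluoride, [Ag+].[F-]
Why: halogen exchange by addition–elimination at the β-carbon of the enedione (vinylogous acyl substitution), driven by precipitation of AgCl, gives the vinylogous acyl fluoride, the most reactive partner for the final coupling.

**Step 13**
Reactants: 18 (3S)-3-ethyl-5,7,8-tris(methoxymethoxy)-3-(trimethylsilyloxy)naphthalene-1,2,4(3H)-trione; 20 2-ethyl-3-fluoro-5,6,8-tris(methoxymethoxy)naphthalene-1,4-dione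
Product: 21 (3S)-3-ethyl-3-{[3-ethyl-5,7,8-tris(methoxymethoxy)-1,4-dioxo-1,4-dihydronaphthalen-2-yl]oxy}-5,7,8-tris(methoxymethoxy)naphthalene-1,2,4(3H)-trione
Conditions: tetrabutylammonium difluorotriphenylsilicate (10 mol %), THF, 4 Å MS, −40 to 0 °C
Reagents that add atoms: none
Why: fluoride-catalysed desilylative addition–elimination (vinylogous acyl substitution), in which catalytic fluoride unmasks the tertiary alkoxide of 18, this adds to the fluorine-bearing carbon of 20 and expels fluoride that carries the chain, so no stoichiometric base meets the hydroxytrione and, because the bond is made at the sp2 carbon, the quaternary (S)-centre is retained.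

**Step 14**
Reactants: 21 hexa-MOM dimer
Product: 22 (3S)-3-ethyl-3-[(3-ethyl-5,7,8-trihydroxy-1,4-dioxo-1,4-dihydronaphthalen-2-yl)oxy]-5,7,8-trihydroxynaphthalene-1,2,4(3H)-trione (CNP0325426.1)
Conditions: TFA–CH2Cl2–H2O (10:88:2), 0 °C to rt; evaporate; reverse-phase chromatography (0.1% HCO2H)
Reagents that add atoms: none
Why: acid-catalysed hydrolysis of the six aryl MOM acetals, which the tertiary-alkyl vinyl ether should survive because ionisation at a carbon flanked by two carbonyls is disfavoured, and the stereocentre has no α-hydrogen to epimerise.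

**Compound list**
1 | hydroquinone (benzene-1,4-diol) | Oc1ccc(O)cc1 | starting material
2 | 4-(methoxymethoxy)phenol | COCOc1ccc(O)cc1 | intermediate
3 | 2-bromo-4-(methoxymethoxy)phenol | COCOc1ccc(O)c(Br)c1 | intermediate
4 | 3-bromo-5-(methoxymethoxy)cyclohexa-3,5-diene-1,2-dione | O=C1C(=O)C(Br)=CC(OCOC)=C1 | intermediate
5 | 3-bromo-5-(methoxymethoxy)benzene-1,2-diol | COCOc1cc(O)c(O)c(Br)c1 | intermediate
6 | 1-bromo-2,3,5-tris(methoxymethoxy)benzene | COCOc1cc(Br)c(OCOC)c(OCOC)c1 | intermediate
7 | squaric acid (3,4-dihydroxycyclobut-3-ene-1,2-dione) | OC1=C(O)C(=O)C1=O | starting material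
8 | dimethyl squarate (3,4-dimethoxycyclobut-3-ene-1,2-dione) | COC1=C(OC)C(=O)C1=O | intermediate
9 | ethylmagnesium bromide | CC[Mg]Br | starting material
10 | 4-ethyl-4-hydroxy-2,3-dimethoxycyclobut-2-en-1-one (racemic) | CCC1(O)C(OC)=C(OC)C1=O | intermediate
11 | 3-ethyl-4-methoxycyclobut-3-ene-1,2-dione | CCC1=C(OC)C(=O)C1=O | intermediate
12 | [2,3,5-tris(methoxymethoxy)phenyl]lithium | [Li]c1cc(OCOC)cc(OCOC)c1OCOC | intermediate
13 | 2-ethyl-4-hydroxy-3-methoxy-4-[2,3,5-tris(methoxymethoxy)phenyl]cyclobut-2-en-1-one (racemic) | CCC1=C(OC)C(O)(c2cc(OCOC)cc(OCOC)c2OCOC)C1=O | intermediate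
14 | 2-ethyl-3-methoxy-5,6,8-tris(methoxymethoxy)naphthalene-1,4-diol | CCc1c(OC)c(O)c2c(OCOC)c(OCOC)cc(OCOC)c2c1O | intermediate
15 | 2-ethyl-3-methoxy-5,6,8-tris(methoxymethoxy)naphthalene-1,4-dione | CCC1=C(OC)C(=O)c2c(OCOC)c(OCOC)cc(OCOC)c2C1=O | intermediate
16 | 2-ethyl-3-hydroxy-5,6,8-tris(methoxymethoxy)naphthalene-1,4-dione | CCC1=C(O)C(=O)c2c(OCOC)c(OCOC)cc(OCOC)c2C1=O | intermediate
17 | (3S)-3-ethyl-3-hydroxy-5,7,8-tris(methoxymethoxy)naphthalene-1,2,4(3H)-trione | O[C@]1(CC)C(=O)C(=O)c2c(OCOC)c(OCOC)cc(OCOC)c2C1=O | intermediate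
18 | (3S)-3-ethyl-5,7,8-tris(methoxymethoxy)-3-(trimethylsilyloxy)naphthalene-1,2,4(3H)-trione | C[Si](C)(C)O[C@]1(CC)C(=O)C(=O)c2c(OCOC)c(OCOC)cc(OCOC)c2C1=O | intermediate
19 | 3-chloro-2-ethyl-5,6,8-tris(methoxymethoxy)naphthalene-1,4-dione | CCC1=C(Cl)C(=O)c2c(OCOC)c(OCOC)cc(OCOC)c2C1=O | intermediate
20 | 2-ethyl-3-fluoro-5,6,8-tris(methoxymethoxy)naphthalene-1,4-dione | CCC1=C(F)C(=O)c2c(OCOC)c(OCOC)cc(OCOC)c2C1=O | intermediate
21 | (3S)-3-ethyl-3-{[3-ethyl-5,7,8-tris(methoxymethoxy)-1,4-dioxo-1,4-dihydronaphthalen-2-yl]oxy}-5,7,8-tris(methoxymethoxy)naphthalene-1,2,4(3H)-trione | CCC1=C(O[C@]2(CC)C(=O)C(=O)c3c(OCOC)c(OCOC)cc(OCOC)c3C2=O)C(=O)c2c(OCOC)c(OCOC)cc(OCOC)c2C1=O | intermediate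
22 | (3S)-3-ethyl-3-[(3-ethyl-5,7,8-trihydroxy-1,4-dioxo-1,4-dihydronaphthalen-2-yl)oxy]-5,7,8-trihydroxynaphthalene-1,2,4(3H)-trione | CCC1=C(O[C@]2(CC)C(=O)C(=O)c3c(O)c(O)cc(O)c3C2=O)C(=O)c2c(O)c(O)cc(O)c2C1=O | target

**Step count**
Total step count: 14.
Longest linear sequence: 9 steps (1, 2, 3, 4, 8, 9, 10, 13, 14; the path through 11 and 12 is equally long; the squarate path 5, 6, 7, 8, 9, 10, 13, 14 is 8).

**Steps most likely to fail**

Step 13, the silyl ether/fluoroquinone coupling: the liberated tertiary alkoxide, flanked by two carbonyls, may undergo α-ketol ring contraction or add too slowly to the hindered fluoroquinone. Fallback: set out from 16 and replace the two-electron coupling by a one-electron dehydrodimerisation. PbO2 in AcOH–CH2Cl2 at rt oxidises 16 to its oxy radical, which couples oxygen to the ethyl-bearing carbon of a second molecule (the known behaviour of 2-hydroxy-3-alkylnaphthoquinones) and gives the racemic hexa-MOM dimer F1. Preparative SFC on a chiral stationary phase then delivers the (S)-enantiomer, and the route is rejoined at 21.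

Step 9, the asymmetric hydroxylation: the strongly stabilised enolate may react sluggishly with the hindered camphor oxaziridine or give low ee. Fallback: from 16, hydroxylate without asymmetric induction using dimethyldioxirane (acetone, 0 °C), which oxidises the enol directly to the racemic hydroxytrione F2. Resolve this by preparative chiral SFC; the (S)-enantiomer is 17, where the route is rejoined.

Step 14, global deprotection of the dimer: the vinylogous ester linkage or the vicinal dione may not survive the acid needed for six MOM groups. Fallback: from 16, remove the MOM groups at the robust monomer stage (3 M HCl, THF, 40 °C) to give the free tetrahydroxyquinone F3. Dehydrodimerise it without protecting groups (PbO2, AcOH, rt) to the racemic natural product F4, and separate the enantiomers by chiral HPLC, arriving directly at 22.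

**Further compounds**
F1 | step 13 | racemic 3-ethyl-3-{[3-ethyl-5,7,8-tris(methoxymethoxy)-1,4-dioxo-1,4-dihydronaphthalen-2-yl]oxy}-5,7,8-tris(methoxymethoxy)naphthalene-1,2,4(3H)-trione | CCC1=C(OC2(CC)C(=O)C(=O)c3c(OCOC)c(OCOC)cc(OCOC)c3C2=O)C(=O)c2c(OCOC)c(OCOC)cc(OCOC)c2C1=O
F2 | step 9 | racemic 3-ethyl-3-hydroxy-5,7,8-tris(methoxymethoxy)naphthalene-1,2,4(3H)-trione | OC1(CC)C(=O)C(=O)c2c(OCOC)c(OCOC)cc(OCOC)c2C1=O
F3 | step 14 | 2-ethyl-3,5,6,8-tetrahydroxynaphthalene-1,4-dione | CCC1=C(O)C(=O)c2c(O)c(O)cc(O)c2C1=O
F4 | step 14 | racemic 3-ethyl-3-[(3-ethyl-5,7,8-trihydroxy-1,4-dioxo-1,4-dihydronaphthalen-2-yl)oxy]-5,7,8-trihydroxynaphthalene-1,2,4(3H)-trione | CCC1=C(OC2(CC)C(=O)C(=O)c3c(O)c(O)cc(O)c3C2=O)C(=O)c2c(O)c(O)cc(O)c2C1=O
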